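## Retrosyn­thetic overview

- The target is reached by desilylation of a bicyclic triketone whose carbocycle is closed last, by an intramolecular vinylogous Claisen condensation that forms C4a–C5 and sets the quaternary centre C4a (chromene numbering: O1, C2(Me2), C3, C4, C4a, C5–C8, C8a).
- Its precursor, an oxan-2-ylidene triketo ester, is made by γ-lavandulylation and C-prenylation of the product of the key step, a two-atom ring expansion of a cyclobutane to the oxane by insertion of an acyl C=O group.
- The cyclobutane comes from (−)-α-pinene by cleavage of its C2=C3 bond; all ten pinene carbons stay (ring carbons C6, C5, C7, C1 → C2, C3, C4, C4a; C2 and its methyl → C8a and C8; C4 and C3 → CH2 and CH= of the C3 prenyl group). The aroyl part comes from silylated methyl protocatechuate, C5–C7 from methyl malonyl chloride, and the lavandulyl group from an oxazolidinone alkylation.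
- Enabling feature: in the cyclobutane the ring carbon with the two methyl groups (tertiary-cation donor, future C2) is bonded to the ring carbon that bears the tricarbonyl acyl group (acceptor, future C4a). When this strained bond ionises, the acyl oxygen reaches the gem-dimethyl carbon through a six-membered array.
- Order of ring formation: cyclobutane (from pinene) → oxane (step 6) → carbocycle (step 13).

Key step: step 6

Assumption: C6 (the CH between the two ring carbonyls) is enolisable, so its configuration is fixed only by the final protonation and the target is drawn as the triketo tautomer of the given SMILES; all numbered starting materials are taken as commercial.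

## Route

Step 1
Reactants: 1 (1S,5S)-(−)-α-pinene
Product: 3 cis-pinonaldehyde [2-((1R,3R)-3-acetyl-2,2-dimethylcyclobutyl)acetaldehyde], via pinene secondary ozonide 2 (not isolated)
Conditions: O3, CH2Cl2, −78 °C; then Me2S, −78 → 23 °C
Reagents that add atoms: ozone, O=[O+][O-]
Why: Ozonolysis with reductive work-up cleaves the only C=C bond to the keto aldehyde and leaves both ring stereocentres untouched.

Step 2
Reactants: 3 cis-pinonaldehyde
Product: 4 1-[(1R,3S)-2,2-dimethyl-3-(3-methylbut-2-en-1-yl)cyclobutyl]ethan-1-one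
Conditions: i-PrPPh3I, n-BuLi, THF, 0 °C; then 3, −78 → 0 °C
Reagents that add atoms: isopropyltriphenylphosphonium iodide, CC(C)[P+](c1ccccc1)(c1ccccc1)c1ccccc1.[I-]
Why: Wittig olefination with a non-stabilised ylide should be much faster at the aldehyde than at the hindered methyl ketone at −78 °C; epimerisation next to the ketone would be harmless because that centre is erased in step 6.

Step 3
Reactants: 5 methyl 3,4-dihydroxybenzoate
Product: 6 methyl 3,4-bis[(triisopropylsilyl)oxy]benzoate
Conditions: i-Pr3SiOTf, 2,6-lutidine, CH2Cl2, 0 → 23 °C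
Reagents that add atoms: triisopropylsilyl trifluoromethanesulfonate, CC(C)[Si](C(C)C)(C(C)C)OS(=O)(=O)C(F)(F)F
Why: Silylation of both phenols; aryl triisopropylsilyl ethers should survive amide bases, mild Lewis acid and carbonate and are removed by fluoride at the end.

Step 4
Reactants: 4 the cyclobutyl methyl ketone, 6 the silylated aryl ester
Product: 7 1-{3,4-bis[(triisopropylsilyl)oxy]phenyl}-3-[(1R,3S)-2,2-dimethyl-3-(3-methylbut-2-en-1-yl)cyclobutyl]propane-1,3-dione
Conditions: LiN(SiMe3)2 (2.5 equiv), THF, −78 °C; then 6, −78 → 23 °C; aq. NH4Cl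
Reagents that add atoms: none
Why: Crossed Claisen condensation of the kinetic methyl-ketone lithium enolate with the aryl ester, driven by deprotonation of the β-diketone formed.

Step 5
Reactants: 7 the β-diketone, 8 methyl 3-chloro-3-oxopropanoate (methyl malonyl chloride)
Product: 9 methyl 4-{3,4-bis[(triisopropylsilyl)oxy]benzoyl}-5-[(1R,3S)-2,2-dimethyl-3-(3-methylbut-2-en-1-yl)cyclobutyl]-3,5-dioxopentanoate (drawn as the keto form)
Conditions: MgCl2, pyridine, CH2Cl2, 0 → 23 °C
Reagents that add atoms: none
Why: C-acylation of the magnesium chelate of a β-diketone with an acid chloride (soft enolisation) places the third acyl group on the central carbon, the future C8.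

Step 6
Reactants: 9 the cyclobutyl triketo ester
Product: 10 methyl (4Z)-5-{3,4-bis[(triisopropylsilyl)oxy]phenyl}-4-[(5R)-6,6-dimethyl-5-(3-methylbut-2-en-1-yl)oxan-2-ylidene]-3,5-dioxopentanoate
Conditions: Sc(OTf)3 (10 mol %), 2,6-di-tert-butyl-4-methylpyridine (15 mol %), 4 Å MS, ClCH2CH2Cl, 40 °C
Reagents that add atoms: none
Why: Proposed new method: Sc(OTf)3 binds the enolised 1,3,5-tricarbonyl of 9 as an O,O-chelate and makes the acyl group on cyclobutane C1 a strong electron sink, so the strained C1–C2 bond (C2 carries the two methyl groups) ionises to a tertiary carbocation and a scandium dienolate. The oxygen of that acyl group, now an enolate oxygen, captures the cation through a six-membered array (SN1 O-alkylation, 6-exo-tet counted from the enolate oxygen), so the C=O unit is inserted into the four-membered ring and the oxane results; a proton shift then brings the double bond into conjugation with both acyl groups. The closest known reaction types are the Cloke–Wilson rearrangement of cyclopropyl ketones to dihydrofurans, the Lewis-acid heterolysis of donor–acceptor cyclobutanes in their formal cycloadditions, and the acid-induced opening of cyclobutyl ketones of the pinane family at the same bond. No stereocentre is created; the one present (C3 of the cyclobutane, C5 of the oxane) is not part of the ionising bond and keeps its configuration. The step needs cleavage of C1–C2 and not C1–C4, which only the gem-dimethyl carbon secures, and capture by the C1 acyl oxygen, the only oxygen that can close a ring smaller than eight atoms; C-capture merely re-forms 9. The hindered pyridine removes triflic acid so that the prenyl double bond and the silyl ethers are left alone; proton loss from the cation and lactonisation of the keto ester to a pyranone are the by-paths to watch.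

Step 7
Reactants: 10 the oxanylidene triketo ester, 11 1-bromo-3-methylbut-2-ene (prenyl bromide)
Product: 12 methyl (4Z)-5-{3,4-bis[(triisopropylsilyl)oxy]phenyl}-4-[(5R)-6,6-dimethyl-5-(3-methylbut-2-en-1-yl)oxan-2-ylidene]-2-(3-methylbut-2-en-1-yl)-3,5-dioxopentanoate (both C2 epimers)
Conditions: K2CO3, acetone, 23 °C
Reagents that add atoms: none
Why: Alkylation of the most acidic C–H (α-carbon of the β-keto ester) with an allylic bromide is C-selective under these conditions; the new centre (future C6) is enolisable and is fixed only at the end.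

Step 8
Reactants: 13 (4R)-4-benzyl-1,3-oxazolidin-2-one, 14 3-methylbut-2-enoyl chloride
Product: 15 (4R)-4-benzyl-3-(3-methylbut-2-enoyl)-1,3-oxazolidin-2-one
Conditions: n-BuLi, THF, −78 °C; then 14, −78 → 0 °C
Reagents that add atoms: none
Why: N-Acylation of the lithiated oxazolidinone auxiliary with an acid chloride.

Step 9
Reactants: 15 the N-acyl oxazolidinone, 11 prenyl bromide
Product: 16 (4R)-4-benzyl-3-[(2R)-5-methyl-2-(prop-1-en-2-yl)hex-4-enoyl]-1,3-oxazolidin-2-one
Conditions: NaN(SiMe3)2, THF, −78 °C; then 11, −78 → −40 °C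
Reagents that add atoms: none
Why: Deconjugative α-alkylation of the chelated sodium dienolate; the benzyl group of the auxiliary shields one face, so the electrophile should enter from the other and give the (2R) centre, by analogy with simple acyl oxazolidinones.

Step 10
Reactants: 16 the alkylated imide
Product: 17 (R)-lavandulol [(2R)-5-methyl-2-(prop-1-en-2-yl)hex-4-en-1-ol]
Conditions: LiBH4, MeOH (1 equiv), Et2O, 0 °C
Reagents that add atoms: none
Why: Reductive cleavage of the N-acyl oxazolidinone with borohydride releases the primary alcohol without touching the stereocentre or the double bonds.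

Step 11
Reactants: 17 (R)-lavandulol
Product: 18 (R)-lavandulyl iodide [(3R)-3-(iodomethyl)-2,6-dimethylhepta-1,5-diene]
Conditions: PPh3, I2, imidazole, CH2Cl2, 0 → 23 °C
Reagents that add atoms: iodine, II
Why: Appel-type iodination of a primary alcohol; substitution occurs at CH2, so the stereocentre is not involved.

Step 12
Reactants: 12 the prenylated oxanylidene triketo ester, 18 (R)-lavandulyl iodide
Product: 19 methyl (4Z)-5-{3,4-bis[(triisopropylsilyl)oxy]phenyl}-4-{(5S)-6,6-dimethyl-5-(3-methylbut-2-en-1-yl)-3-[(2S)-5-methyl-2-(prop-1-en-2-yl)hex-4-en-1-yl]oxan-2-ylidene}-2-(3-methylbut-2-en-1-yl)-3,5-dioxopentanoate (epimers at oxane C3 and at C2 of the chain)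
Conditions: LiN(iPr)2 (2.2 equiv), THF–DMPU (5:1), −78 → −40 °C; then 18, −40 → 0 °C; aq. NH4Cl
Reagents that add atoms: none
Why: Dianion alkylation: the first equivalent of base takes the β-keto ester proton, the second the γ-proton at oxane C3 of the vinylogous aryl ketone, and only this more basic γ-carbanion should attack the primary iodide; the new centre need not be controlled because it is deprotonated again in step 13.

Step 13
Reactants: 19 the lavandulylated triketo ester
Product: 20 (3S,4aR,6S)-8-{3,4-bis[(triisopropylsilyl)oxy]benzoyl}-2,2-dimethyl-3,6-bis(3-methylbut-2-en-1-yl)-4a-[(2S)-5-methyl-2-(prop-1-en-2-yl)hex-4-en-1-yl]-3,4-dihydro-2H-chromene-5,7(4aH,6H)-dione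
Conditions: KOt-Bu (2.2 equiv), t-BuOH–THF (1:4), 0 → 40 °C; then AcOH, −20 °C
Reagents that add atoms: none
Why: Intramolecular vinylogous Claisen (Dieckmann-type, 6-exo-trig) acylation of the γ-carbanion at oxane C3 by the methyl ester closes the carbocycle and is driven by the triketone enolate; the ring fusion forces the new C5 carbonyl carbon pseudo-equatorial and the lavandulylmethyl group axial on the oxane, so only closure on the face that leaves the C3 prenyl group equatorial avoids a 1,3-diaxial clash and should set C4a, and the acidic quench protonates C6 anti to the axial lavandulylmethyl group.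

Step 14
Reactants: 20 the bis-silyl ether
Product: 21 (3S,4aR,6S)-8-(3,4-dihydroxybenzoyl)-2,2-dimethyl-3,6-bis(3-methylbut-2-en-1-yl)-4a-[(2S)-5-methyl-2-(prop-1-en-2-yl)hex-4-en-1-yl]-3,4-dihydro-2H-chromene-5,7(4aH,6H)-dione (CNP0250793.1)
Conditions: Et3N·3HF, THF–MeCN (1:1), 0 → 23 °C
Reagents that add atoms: none
Why: Fluoride desilylation of the two aryl silyl ethers under nearly neutral conditions should leave the enol ether, the enolisable triketone and the four double bonds alone.

## Compound list

1 | (1S,5S)-(−)-α-pinene | CC1=CC[C@H]2C[C@@H]1C2(C)C | starting material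
2 | secondary ozonide of 1 (1,2,4-trioxolane; mixture at the two new centres) | CC12OOC(O1)C[C@H]3C[C@@H]2C3(C)C | intermediate
3 | cis-pinonaldehyde, 2-[(1R,3R)-3-acetyl-2,2-dimethylcyclobutyl]acetaldehyde | O=CC[C@H]1C[C@@H](C(C)=O)C1(C)C | intermediate
4 | 1-[(1R,3S)-2,2-dimethyl-3-(3-methylbut-2-en-1-yl)cyclobutyl]ethan-1-one | CC(C)=CC[C@H]1C[C@@H](C(C)=O)C1(C)C | intermediate
5 | methyl 3,4-dihydroxybenzoate | COC(=O)c1ccc(O)c(O)c1 | starting material
6 | methyl 3,4-bis[(triisopropylsilyl)oxy]benzoate | COC(=O)c1ccc(O[Si](C(C)C)(C(C)C)C(C)C)c(O[Si](C(C)C)(C(C)C)C(C)C)c1 | intermediate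
7 | 1-{3,4-bis[(triisopropylsilyl)oxy]phenyl}-3-[(1R,3S)-2,2-dimethyl-3-(3-methylbut-2-en-1-yl)cyclobutyl]propane-1,3-dione | CC(C)=CC[C@H]1C[C@@H](C(=O)CC(=O)c2ccc(O[Si](C(C)C)(C(C)C)C(C)C)c(O[Si](C(C)C)(C(C)C)C(C)C)c2)C1(C)C | intermediate
8 | methyl 3-chloro-3-oxopropanoate | COC(=O)CC(Cl)=O | starting material
9 | methyl 4-{3,4-bis[(triisopropylsilyl)oxy]benzoyl}-5-[(1R,3S)-2,2-dimethyl-3-(3-methylbut-2-en-1-yl)cyclobutyl]-3,5-dioxopentanoate | CC(C)=CC[C@H]1C[C@@H](C(=O)C(C(=O)CC(=O)OC)C(=O)c2ccc(O[Si](C(C)C)(C(C)C)C(C)C)c(O[Si](C(C)C)(C(C)C)C(C)C)c2)C1(C)C | intermediate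
10 | methyl (4Z)-5-{3,4-bis[(triisopropylsilyl)oxy]phenyl}-4-[(5R)-6,6-dimethyl-5-(3-methylbut-2-en-1-yl)oxan-2-ylidene]-3,5-dioxopentanoate (push–pull double bond, geometry labile) | CC(C)=CC[C@H]1CC/C(=C(/C(=O)c2ccc(O[Si](C(C)C)(C(C)C)C(C)C)c(O[Si](C(C)C)(C(C)C)C(C)C)c2)C(=O)CC(=O)OC)OC1(C)C | intermediate
11 | 1-bromo-3-methylbut-2-ene (prenyl bromide) | CC(C)=CCBr | starting material
12 | C2-prenyl derivative of 10 (both C2 epimers) | CC(C)=CC[C@H]1CC/C(=C(/C(=O)c2ccc(O[Si](C(C)C)(C(C)C)C(C)C)c(O[Si](C(C)C)(C(C)C)C(C)C)c2)C(=O)C(CC=C(C)C)C(=O)OC)OC1(C)C | intermediate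
13 | (4R)-4-benzyl-1,3-oxazolidin-2-one | O=C1N[C@H](Cc2ccccc2)CO1 | starting material
14 | 3-methylbut-2-enoyl chloride | CC(C)=CC(Cl)=O | starting material
15 | (4R)-4-benzyl-3-(3-methylbut-2-enoyl)-1,3-oxazolidin-2-one | CC(C)=CC(=O)N1[C@H](Cc2ccccc2)COC1=O | intermediate
16 | (4R)-4-benzyl-3-[(2R)-5-methyl-2-(prop-1-en-2-yl)hex-4-enoyl]-1,3-oxazolidin-2-one | C=C(C)[C@@H](CC=C(C)C)C(=O)N1[C@H](Cc2ccccc2)COC1=O | intermediate
17 | (R)-lavandulol | C=C(C)[C@@H](CC=C(C)C)CO | intermediate
18 | (R)-lavandulyl iodide, (3R)-3-(iodomethyl)-2,6-dimethylhepta-1,5-diene | C=C(C)[C@@H](CC=C(C)C)CI | intermediate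
19 | oxane-C3 (2S)-lavandulyl derivative of 12 (epimers at oxane C3 and chain C2) | C=C(C)[C@@H](CC=C(C)C)CC1C[C@H](CC=C(C)C)C(C)(C)O/C1=C(\C(=O)c1ccc(O[Si](C(C)C)(C(C)C)C(C)C)c(O[Si](C(C)C)(C(C)C)C(C)C)c1)C(=O)C(CC=C(C)C)C(=O)OC | intermediate
20 | bis(triisopropylsilyl) ether of the target, (3S,4aR,6S) | C=C(C)[C@@H](CC=C(C)C)C[C@@]12C[C@H](CC=C(C)C)C(C)(C)OC1=C(C(=O)c1ccc(O[Si](C(C)C)(C(C)C)C(C)C)c(O[Si](C(C)C)(C(C)C)C(C)C)c1)C(=O)[C@@H](CC=C(C)C)C2=O | intermediate
21 | CNP0250793.1, (3S,4aR,6S)-8-(3,4-dihydroxybenzoyl)-2,2-dimethyl-3,6-bis(3-methylbut-2-en-1-yl)-4a-[(2S)-5-methyl-2-(prop-1-en-2-yl)hex-4-en-1-yl]-3,4-dihydro-2H-chromene-5,7(4aH,6H)-dione | C=C(C)[C@@H](CC=C(C)C)C[C@@]12C[C@H](CC=C(C)C)C(C)(C)OC1=C(C(=O)c1ccc(O)c(O)c1)C(=O)[C@@H](CC=C(C)C)C2=O | target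

## Step count and risks

Total step count: 14. Longest linear sequence: 9 steps (1, 2, 4, 5, 6, 7, 12, 13, 14).

Step 6 (proposed new method). The ionisation may not set in below the temperature at which the cation sheds a proton or the triketo ester lactonises to a pyranone. The fallback sets out from 9 and comes back at 10, and opens the bond and closes the ring in two operations of known type. Me3SiI (from Me3SiCl and NaI, MeCN, −20 °C) cleaves the acyl-substituted cyclobutane at the gem-dimethyl carbon, as it does with bicyclic pinane ketones, and after hydrolytic work-up gives the tertiary iodide methyl (8R)-4-{3,4-bis[(triisopropylsilyl)oxy]benzoyl}-8-(2-iodopropan-2-yl)-11-methyl-3,5-dioxododec-10-enoate F1. AgOTf with 2,6-di-tert-butyl-4-methylpyridine in CH2Cl2 at −40 °C then ionises the iodide, and the enol oxygen closes the oxane to 10.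

Step 13. Closure at a tertiary γ-carbanion may be outpaced by O-acylation to a pyranone, or may go with poor facial selectivity. The fallback sets out from 12 and comes back at 20, with the order of ring closure and alkylation reversed. KOt-Bu in t-BuOH–THF closes the carbocycle of 12 at its unhindered CH2 and gives, after tautomerisation, the aromatic chromane {(3S)-5,7-dihydroxy-2,2-dimethyl-3,6-bis(3-methylbut-2-en-1-yl)-3,4-dihydro-2H-chromen-8-yl}{3,4-bis[(triisopropylsilyl)oxy]phenyl}methanone F2. Dearomative C-alkylation of its lithium salt at C4a with 18 (LiN(SiMe3)2, toluene, 60 °C), axial and anti to the C3 prenyl group, gives 20; this is the usual entry to dearomatised acylphloroglucinols, though slow with an unactivated iodide.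

Step 12. Slow substitution at the β-branched primary iodide may let elimination or O-alkylation compete, and the dianion may close the carbocycle too early. The fallback sets out from 7 and comes back at 19, with the lavandulyl group put on before the ester is present. The dianion of 7 (LiN(iPr)2, 2.2 equiv) is alkylated with 18 at cyclobutane C1 to give the C1-lavandulyl derivative of 7 F3 (either C1 epimer; this centre is erased later). Acylation with 8 as in step 5 gives the C1-lavandulyl derivative of 9 F4, ring expansion as in step 6 gives 19 without its chain prenyl group F5, and prenylation with 11 as in step 7 gives 19.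

Further compounds
F1 | step 6 | methyl (8R)-4-{3,4-bis[(triisopropylsilyl)oxy]benzoyl}-8-(2-iodopropan-2-yl)-11-methyl-3,5-dioxododec-10-enoate | CC(C)=CC[C@H](C(C)(C)I)CCC(=O)C(C(=O)CC(=O)OC)C(=O)c1ccc(O[Si](C(C)C)(C(C)C)C(C)C)c(O[Si](C(C)C)(C(C)C)C(C)C)c1
F2 | step 13 | {(3S)-5,7-dihydroxy-2,2-dimethyl-3,6-bis(3-methylbut-2-en-1-yl)-3,4-dihydro-2H-chromen-8-yl}{3,4-bis[(triisopropylsilyl)oxy]phenyl}methanone | CC(C)=CC[C@H]1Cc2c(O)c(CC=C(C)C)c(O)c(C(=O)c3ccc(O[Si](C(C)C)(C(C)C)C(C)C)c(O[Si](C(C)C)(C(C)C)C(C)C)c3)c2OC1(C)C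
F3 | step 12 | C1-lavandulyl derivative of 7 (either C1 epimer) | C=C(C)[C@@H](CC=C(C)C)CC1(C(=O)CC(=O)c2ccc(O[Si](C(C)C)(C(C)C)C(C)C)c(O[Si](C(C)C)(C(C)C)C(C)C)c2)C[C@H](CC=C(C)C)C1(C)C
F4 | step 12 | C1-lavandulyl derivative of 9 (either C1 epimer) | C=C(C)[C@@H](CC=C(C)C)CC1(C(=O)C(C(=O)CC(=O)OC)C(=O)c2ccc(O[Si](C(C)C)(C(C)C)C(C)C)c(O[Si](C(C)C)(C(C)C)C(C)C)c2)C[C@H](CC=C(C)C)C1(C)C
F5 | step 12 | 19 without the prenyl group at C2 of the chain (epimers at oxane C3) | C=C(C)[C@@H](CC=C(C)C)CC1C[C@H](CC=C(C)C)C(C)(C)O/C1=C(\C(=O)c1ccc(O[Si](C(C)C)(C(C)C)C(C)C)c(O[Si](C(C)C)(C(C)C)C(C)C)c1)C(=O)CC(=O)OC
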